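**Plan**

Ring numbering used throughout (furo[3,2-c][1,2]dioxin-6-one): O1, O2, C3 (methyl and side chain), C4 (CH2), C4a (methyl, lactone oxygen), O5, C6 (C=O), C7, C7a (CH–O1).

1. Retrosynthesis: (a) return the C3 side chain to an alkyne, a slim helper for the C3 center; (b) cut C3–C4 of the 1,2-dioxane and, in the same event, O5–C4a of the lactone, leaving an acyclic β-peroxy acid with an isopropenyl group and a mixed methoxy peroxyketal; (c) cut O1–C7a to a dienal and an α-methoxy hydroperoxide; (d) derive the hydroperoxide from an ynone ketal built from (8-bromooctyl)benzene, acetylide and an acetyl donor.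
2. Forward: alkyne, ynone, ketal, hydroperoxy ketal; organocatalytic peroxidation of 4-methylpenta-2,4-dienal joins the halves through O1–C7a; oxidation to the acid; one cationic cascade closes the 1,2-dioxane (C3–C4) and then the γ-lactone (O5–C4a); diimide saturates the alkyne.
3. Stereochemistry: C7a from the amine catalyst; C4a from the two-carbon carboxyl tether (cis fusion); C3 from the chair transition state of the cascade, where the alkynyl group takes the axial site; both ketal epimers converge on one peroxycarbenium ion.
4. Enabling feature: C3 carries the peroxide oxygen O2, so it is a latent peroxycarbenium carbon (ketone plus hydroperoxide). C4a carries a methyl group and the lactone oxygen O5, lies 1,3 to C3 and γ to the C6 carbonyl, so C4=C4a is a latent isopropenyl alkene whose Markovnikov cation is captured by the C6 carboxyl.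

Key step: step 8

Assumption: the (R)-configured diarylprolinol silyl ether is taken to deliver the oxygen nucleophile to the enal face that gives (R) at the future C7a, the sense this catalyst class shows with oxygen nucleophiles on (E)-enals; if the sense were opposite, the (S)-catalyst would be used.

**Step 1**
Reactants: 1 (8-bromooctyl)benzene; 2 lithium acetylide–ethylenediamine complex
Product: 3 (dec-9-yn-1-yl)benzene
Conditions: DMSO, 15 °C → rt
Reagents that add atoms: none
Why: SN2 alkylation of the acetylide anion by an unbranched primary bromide in a dipolar aprotic solvent (acetylide alkylation); no stereocenter is formed.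

**Step 2**
Reactants: 3 (dec-9-yn-1-yl)benzene; 4 N-methoxy-N-methylacetamide
Product: 6 12-phenyldodec-3-yn-2-one, via lithium acetylide 5 (not isolated)
Conditions: n-BuLi, THF, −78 °C; then 4, −78 → 0 °C; aq. NH4Cl
Reagents that add atoms: none
Why: Deprotonation of the terminal alkyne and acylation by the N-methoxy-N-methylamide (Weinreb ketone synthesis) should stop cleanly at the ynone without over-addition.

**Step 3**
Reactants: 6 12-phenyldodec-3-yn-2-one
Product: 7 (11,11-dimethoxydodec-9-yn-1-yl)benzene
Conditions: HC(OMe)3, MeOH, p-toluenesulfonic acid monohydrate (cat.), rt; Et3N quench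
Reagents that add atoms: trimethyl orthoformate COC(OC)OC; methanol CO
Why: Acid-catalysed ketalization with the orthoester as methoxy source and water scavenger; the conjugated triple bond should be left alone because conjugate addition of methanol needs base or a nucleophilic catalyst.

**Step 4**
Reactants: 7 (11,11-dimethoxydodec-9-yn-1-yl)benzene
Product: 8 2-methoxy-12-phenyldodec-3-yn-2-yl hydroperoxide (racemic)
Conditions: anhydrous H2O2 in Et2O (3 equiv), camphorsulfonic acid (cat.), 0 °C, short contact time; NaHCO3 quench
Reagents that add atoms: hydrogen peroxide OO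
Why: Acid-catalysed exchange of one ketal methoxy group for hydroperoxide through the propargylic oxocarbenium ion (perhydrolysis of a ketal to an α-alkoxy hydroperoxide); excess H2O2 should suppress bis-peroxide formation, and the new ketal center forms racemic, which is of no consequence because step 8 erases it.

**Step 5**
Reactants: 9 methacrolein; 10 (triphenylphosphoranylidene)acetaldehyde
Product: 11 (2E)-4-methylpenta-2,4-dienal
Conditions: methacrolein (excess), toluene, 40 °C; product kept cold and used as a solution
Reagents that add atoms: none
Why: Wittig olefination with the stabilized formylmethylene ylide should give the (E)-enal, the excess of volatile methacrolein keeping the product dienal from a second homologation.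

**Step 6**
Reactants: 11 (2E)-4-methylpenta-2,4-dienal; 8 2-methoxy-12-phenyldodec-3-yn-2-yl hydroperoxide
Product: 12 (3R)-3-[(2-methoxy-12-phenyldodec-3-yn-2-yl)peroxy]-4-methylpent-4-enal (both epimers at the ketal carbon)
Conditions: (R)-2-{bis[3,5-bis(trifluoromethyl)phenyl][(trimethylsilyl)oxy]methyl}pyrrolidine (20 mol %), PhCO2H (20 mol %), 11 (1.5 equiv), toluene, −20 → 0 °C
Reagents that add atoms: none
Why: Catalytic enantioselective peroxidation of an α,β-unsaturated aldehyde (oxa-Michael addition of a hydroperoxide under iminium catalysis), in which the diaryl(silyloxy)methyl group shields one face of the (E)-iminium ion so that the peroxide oxygen adds to the β-carbon from the open face and sets the future C7a as R, attack at the β-carbon being the normal course for 2,4-dienals under iminium activation and the acid cocatalyst protonating the peroxy enamine before it can close to an epoxide.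

**Step 7**
Reactants: 12 (3R)-3-[(2-methoxy-12-phenyldodec-3-yn-2-yl)peroxy]-4-methylpent-4-enal
Product: 13 (3R)-3-[(2-methoxy-12-phenyldodec-3-yn-2-yl)peroxy]-4-methylpent-4-enoic acid (both epimers at the ketal carbon)
Conditions: NaClO2, NaH2PO4, 2-methylbut-2-ene (large excess), t-BuOH/H2O, 0 °C
Reagents that add atoms: sodium chlorite [Na+].[O-]Cl=O
Why: Pinnick oxidation converts the aldehyde to the acid under buffered, mildly acidic conditions that should leave the propargylic peroxyketal, the O–O bond, the alkyne and the C7a center untouched, the alkene scavenger removing hypochlorous acid before it can add to the isopropenyl group.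

**Step 8**
Reactants: 13 (3R)-3-[(2-methoxy-12-phenyldodec-3-yn-2-yl)peroxy]-4-methylpent-4-enoic acid
Product: 17 (3S,4aR,7aR)-3,4a-dimethyl-3-(10-phenyldec-1-yn-1-yl)tetrahydrofuro[3,2-c][1,2]dioxin-6(3H)-one, via trimethylsilyl ester 14 (not isolated), via peroxycarbenium ion 15 (not isolated), via dioxanyl cation 16 (not isolated)
Conditions: Me3SiOTf (1.2 equiv), 2,6-di-tert-butyl-4-methylpyridine (1.3 equiv), CH2Cl2, −78 → −40 °C; aq. NaHCO3
Reagents that add atoms: none
Why: Proposed new method: Me3SiOTf silylates the acid and then removes the methoxy group of either ketal epimer of 13 to give one planar peroxycarbenium ion, whose carbon (future C3) is attacked by the CH2 terminus of the isopropenyl group (future C4) in the Markovnikov sense while the silyl ester oxygen captures the tertiary cation at C4a and releases Me3Si+ to carry the chain. The closest known reaction types are the Lewis acid-mediated capture of peroxycarbenium ions from peroxyketals by allylsilanes, silyl enol ethers and alkenes, the Prins cyclization, and cation–olefin cyclizations terminated by a carboxyl group; what is new is their union on a peroxide with an unactivated alkene. The 1,2-dioxane closes 6-endo-trig on the alkene (both alkene carbons and the C=O+ bond lie inside the ring, as in a Prins cyclization) and the γ-lactone closes 5-exo-trig on the same alkene, anti to the new C3–C4 bond. C4a is controlled by the tether, because the acetate arm on C7a can reach the cation only on its own face, so the lactone is cis-fused. C3 is controlled in a chair-like transition state in which the acetate arm on C7a is axial (no allylic 1,2-strain with the in-plane C4a methyl, no 1,3-diaxial partner because the flanking ring positions are O2 and the sp2 carbon C4, carboxyl anti to the forming bond), the C4a methyl is pseudo-axial on the other face, and the rod-like alkynyl group rather than the methyl group takes the axial site on C3 syn to that methyl, which places the chain trans to the lactone as the target requires. The step needs ionization at the methoxy and not the peroxy oxygen (secured by the more basic ether oxygen), protection of the isopropenyl group from protonation (hindered base, no free acid) and C–C bond formation ahead of Criegee/Hock-type O–O heterolysis (low temperature, intramolecular six-ring closure), and it is stereoconvergent because the ketal center is erased on ionization.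

**Step 9**
Reactants: 17 (3S,4aR,7aR)-3,4a-dimethyl-3-(10-phenyldec-1-yn-1-yl)tetrahydrofuro[3,2-c][1,2]dioxin-6(3H)-one
Product: 18 (3R,4aR,7aR)-3,4a-dimethyl-3-(10-phenyldecyl)tetrahydrofuro[3,2-c][1,2]dioxin-6(3H)-one (the target)
Conditions: KO2C–N=N–CO2K (large excess, in portions), AcOH, MeOH/CH2Cl2, 0 °C → rt
Reagents that add atoms: none
Why: Diimide reduction transfers H2 in a concerted syn fashion to the triple bond and then to the cis-alkene and should not touch the O–O bond, the lactone or the arene, so that no stereocenter is affected (the C3 descriptor changes from S to R only because the ligand priorities change).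

**Compound list**

1 | (8-bromooctyl)benzene | BrCCCCCCCCc1ccccc1 | starting material
2 | lithium acetylide–ethylenediamine complex | [Li]C#C.NCCN | starting material
3 | (dec-9-yn-1-yl)benzene (10-phenyldec-1-yne) | C#CCCCCCCCCc1ccccc1 | intermediate
4 | N-methoxy-N-methylacetamide | CC(=O)N(C)OC | starting material
5 | (10-phenyldec-1-yn-1-yl)lithium (lithium acetylide of 3) | [Li]C#CCCCCCCCCc1ccccc1 | intermediate
6 | 12-phenyldodec-3-yn-2-one | CC(=O)C#CCCCCCCCCc1ccccc1 | intermediate
7 | (11,11-dimethoxydodec-9-yn-1-yl)benzene (dimethyl ketal of 6) | CC(OC)(OC)C#CCCCCCCCCc1ccccc1 | intermediate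
8 | 2-methoxy-12-phenyldodec-3-yn-2-yl hydroperoxide (racemic) | CC(OC)(OO)C#CCCCCCCCCc1ccccc1 | intermediate
9 | methacrolein (2-methylprop-2-enal) | C=C(C)C=O | starting material
10 | (triphenylphosphoranylidene)acetaldehyde | O=CC=P(c1ccccc1)(c1ccccc1)c1ccccc1 | starting material
11 | (2E)-4-methylpenta-2,4-dienal | C=C(C)/C=C/C=O | intermediate
12 | (3R)-3-[(2-methoxy-12-phenyldodec-3-yn-2-yl)peroxy]-4-methylpent-4-enal, both ketal epimers | C=C(C)[C@@H](CC=O)OOC(C)(OC)C#CCCCCCCCCc1ccccc1 | intermediate
13 | (3R)-3-[(2-methoxy-12-phenyldodec-3-yn-2-yl)peroxy]-4-methylpent-4-enoic acid, both ketal epimers | C=C(C)[C@@H](CC(=O)O)OOC(C)(OC)C#CCCCCCCCCc1ccccc1 | intermediate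
14 | trimethylsilyl ester of 13 | C=C(C)[C@@H](CC(=O)O[Si](C)(C)C)OOC(C)(OC)C#CCCCCCCCCc1ccccc1 | intermediate
15 | peroxycarbenium ion from 14 (triflate) | C=C(C)[C@@H](CC(=O)O[Si](C)(C)C)O[O+]=C(C)C#CCCCCCCCCc1ccccc1.[O-]S(=O)(=O)C(F)(F)F | intermediate
16 | 1,2-dioxan-4-yl tertiary cation after C3–C4 bond formation (triflate) | C[C@@]1(C#CCCCCCCCCc2ccccc2)C[C+](C)[C@@H](CC(=O)O[Si](C)(C)C)OO1.[O-]S(=O)(=O)C(F)(F)F | intermediate
17 | (3S,4aR,7aR)-3,4a-dimethyl-3-(10-phenyldec-1-yn-1-yl)tetrahydrofuro[3,2-c][1,2]dioxin-6(3H)-one | C[C@@]1(C#CCCCCCCCCc2ccccc2)C[C@@]2(C)OC(=O)C[C@H]2OO1 | intermediate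
18 | (3R,4aR,7aR)-3,4a-dimethyl-3-(10-phenyldecyl)tetrahydrofuro[3,2-c][1,2]dioxin-6(3H)-one | C[C@@]1(CCCCCCCCCCc2ccccc2)C[C@@]2(C)OC(=O)C[C@H]2OO1 | target

**Step count**

Total: 9 steps. Longest linear sequence: 8 steps (steps 1, 2, 3, 4, 6, 7, 8, 9; compound 1 to compound 18).

**Steps most likely to fail**

1. Step 8 (the proposed cascade). After ionization, heterolysis of the O–O bond (Criegee/Hock-type fragmentation) or reversible capture of the peroxycarbenium carbon by the ester carbonyl may outrun attack by the weakly nucleophilic isopropenyl group. The tertiary cation may also lose a proton instead of lactonizing, and facial selectivity at C3 may fall short of the chair model.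
 Fallback (known chemistry): the event is divided into a Hosomi–Sakurai ring closure with a much stronger π-nucleophile and a separate acid-mediated lactonization. It sets out from 8 and 10 and comes back at 17. Commercial 2-[(trimethylsilyl)methyl]prop-2-en-1-ol would be oxidized with MnO2 in CH2Cl2 to 2-[(trimethylsilyl)methyl]prop-2-enal F1. Wittig olefination with 10 would give (2E)-4-[(trimethylsilyl)methyl]penta-2,4-dienal F2. Peroxidation with 8 under the conditions of step 6 would give (3R)-3-[(2-methoxy-12-phenyldodec-3-yn-2-yl)peroxy]-4-[(trimethylsilyl)methyl]pent-4-enal F3, and chlorite oxidation as in step 7 the corresponding pent-4-enoic acid F4. Catalytic Me3SiOTf in CH2Cl2 at −78 °C would then close the 1,2-dioxane by intramolecular allylation of the peroxycarbenium ion, with loss of the silyl group, to give 2-[(3R,6S)-6-methyl-4-methylidene-6-(10-phenyldec-1-yn-1-yl)-1,2-dioxan-3-yl]acetic acid F5. The same chair argument (axial alkynyl group) is expected to govern C3. Catalytic CF3SO3H in CH2Cl2 at −20 °C would protonate the exocyclic alkene in the Markovnikov sense and the carboxyl would close the cis-fused lactone, giving 17.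

2. Step 6. Addition of the bulky, racemic tertiary hydroperoxide may be slow or poorly face-selective. The β-peroxy enamine may close to the epoxy aldehyde, and some attack at the diene terminus is possible.
 Fallback: the peroxide oxygen is brought in with a small achiral donor of the established kind and the C3 fragment is transferred afterwards. It sets out from 11 (and uses 7) and comes back at 13. Ozonolysis of 2,3-dimethylbut-2-ene in MeOH/CH2Cl2 at −78 °C would give 2-methoxypropan-2-yl hydroperoxide F6. Its addition to 11 under the conditions of step 6 would give (3R)-3-[(2-methoxypropan-2-yl)peroxy]-4-methylpent-4-enal F7; the small donor is also less biased toward the unhindered diene terminus. Chlorite oxidation would give (3R)-3-[(2-methoxypropan-2-yl)peroxy]-4-methylpent-4-enoic acid F8. Hydrolysis with AcOH/H2O/THF would release (3R)-3-hydroperoxy-4-methylpent-4-enoic acid F9. Acid-catalysed exchange of F9 with ketal 7 (camphorsulfonic acid cat., CH2Cl2, 0 °C) would give 13.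

3. Step 4. The exchange may run on to the geminal dihydroperoxide or condense to bis-peroxides, so that the mono-hydroperoxy ketal is obtained only as part of a mixture.
 Fallback: the hydroperoxy ketal is made by trapping a carbonyl oxide instead of by exchange. It sets out from 6 and comes back at 8. Wittig olefination of 6 with the ylide from (methoxymethyl)triphenylphosphonium chloride and NaN(SiMe3)2 (THF, −78 → 0 °C) would give the enol ether 1-methoxy-2-methyl-12-phenyldodec-1-en-3-yne F10 as an E/Z mixture. Ozonolysis in MeOH/CH2Cl2 at −78 °C, stopped when the electron-rich enol ether is consumed, would cleave it to methyl formate and the alkynyl carbonyl oxide, which methanol traps as 8.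

**Further compounds**

F1 | step 8 | 2-[(trimethylsilyl)methyl]prop-2-enal | C=C(C[Si](C)(C)C)C=O
F2 | step 8 | (2E)-4-[(trimethylsilyl)methyl]penta-2,4-dienal | C=C(C[Si](C)(C)C)/C=C/C=O
F3 | step 8 | (3R)-3-[(2-methoxy-12-phenyldodec-3-yn-2-yl)peroxy]-4-[(trimethylsilyl)methyl]pent-4-enal | C=C(C[Si](C)(C)C)[C@@H](CC=O)OOC(C)(OC)C#CCCCCCCCCc1ccccc1
F4 | step 8 | (3R)-3-[(2-methoxy-12-phenyldodec-3-yn-2-yl)peroxy]-4-[(trimethylsilyl)methyl]pent-4-enoic acid | C=C(C[Si](C)(C)C)[C@@H](CC(=O)O)OOC(C)(OC)C#CCCCCCCCCc1ccccc1
F5 | step 8 | 2-[(3R,6S)-6-methyl-4-methylidene-6-(10-phenyldec-1-yn-1-yl)-1,2-dioxan-3-yl]acetic acid | C[C@@]1(C#CCCCCCCCCc2ccccc2)CC(=C)[C@@H](CC(=O)O)OO1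
F6 | step 6 | 2-methoxypropan-2-yl hydroperoxide | COC(C)(C)OO
F7 | step 6 | (3R)-3-[(2-methoxypropan-2-yl)peroxy]-4-methylpent-4-enal | C=C(C)[C@@H](CC=O)OOC(C)(C)OC
F8 | step 6 | (3R)-3-[(2-methoxypropan-2-yl)peroxy]-4-methylpent-4-enoic acid | C=C(C)[C@@H](CC(=O)O)OOC(C)(C)OC
F9 | step 6 | (3R)-3-hydroperoxy-4-methylpent-4-enoic acid | C=C(C)[C@@H](CC(=O)O)OO
F10 | step 4 | 1-methoxy-2-methyl-12-phenyldodec-1-en-3-yne (E/Z mixture) | COC=C(C)C#CCCCCCCCCc1ccccc1
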